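## Analysis of the target

The target is a flavonol: the kaempferol skeleton with a 1,1‑dimethylallyl (2‑methylbut‑3‑en‑2‑yl, "reverse prenyl") group on C8. Ring A (C4a, C5–C8, C8a) is a phloroglucinol ring with oxygen on C5, C7 and C8a (O1), ring C is the 3‑hydroxy‑4‑pyranone (O1, C2, C3, C4), and ring B is a 4‑hydroxyphenyl group on C2. There is no stereocentre; the only sp3 carbons are the quaternary C1'' and its two methyl groups. The sensitive part is the tertiary allyl group beside the free C7 hydroxyl. Acid lets that phenol add to the vinyl group (dihydrofuran formation) or ionises the C8–C1'' bond, after which the allyl unit can return in the linear form or at C6. The vinyl group rules out hydrogenolysis, and the free polyphenol is easily oxidised in base. The synthesis is hard for two reasons: a quaternary carbon must be attached to C8, wedged between C7–O and C8a–O, without forming the linear prenyl or the C6 isomer, and four hydroxyl groups must be unveiled without acid. The strategy rests on the contiguous triad C8a(O)–C8(C)–C7(O) of ring A. This is the pattern a 3‑alkoxybenzyne leaves when a heteroatom adds to the aryne carbon far from the alkoxy group and a carbon group ends on the aryne carbon next to it.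

## Retrosynthetic reasoning

24 to 23. The three O–CH3 bonds at O5, O7 and O4' are cut last. Methyl is kept because the methyl on O7 is delivered by the key step itself, and because aryl methyl ethers can be removed by a soft nucleophile in a medium that contains no acid. The forward reaction has to cleave three ethers while leaving the vinyl group and the C8–C1'' bond alone.

23 to 21. Ring C is opened at O1–C2 and at the C3–OH bond, which leads to the 2'‑hydroxychalcone 21. An oxidative cyclisation in alkaline peroxide makes the pyranone and the C3 hydroxyl together, through dihydroflavonol 22, and nucleophilic peroxide does not touch an isolated vinyl group. The forward reaction has to close the six‑membered ring and not the five‑membered one.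

21 to 18 and 19. The C2=C3 double bond is cut to the methyl ketone 18 and the aldehyde 19. This brings in ring B convergently by an aldol condensation (through 20) that needs only base.

18 to 16. The free hydroxyl of 18, the future O1, is traced back to a methyl ether. Of the two methoxy groups ortho to the acetyl group in 16, only the one that also neighbours the tertiary alkyl group may be cleaved, because it defines which oxygen closes ring C and hence whether the allyl group ends on C8 or C6. Chelation to the carbonyl group (boron chelate 17) and the out‑of‑plane twist of this methoxy group are the handles.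

16 to 13. The C4a–C4 bond (aryl–acetyl) is cut. Compound 13 has a mirror plane through the tertiary alkyl group, so its two ring hydrogens are equivalent and each lies between two methoxy groups. The acetyl group can therefore be brought in by ring metalation (14) and acyl transfer (15) with no regiochemical question and no acid. An electrophilic acylation is kept only as a reserve, because acid threatens the tertiary allyl group on so electron‑rich a ring.

13 to 8 and 10. This is the key disconnection: C7–O and C8–C1'' are cut together. Forward, the aryne 11 released from 8 takes up the oxygen of the allyl methyl ether 10 at the carbon remote from its flanking methoxy group. The zwitterion 12 then passes the allyl group from oxygen to the neighbouring carbanion with inversion, so the quaternary carbon arrives on the ring and the methyl group stays on oxygen. Two skeletal bonds are gained and the reverse‑prenyl connectivity is written into the mechanism. Cutting only C8–C1'' would mean alkylating an arene with a tertiary allyl electrophile, which favours the linear isomer.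

8 to 6, 2 and 1; 10 to 9. The silyl triflate 8 is taken back through its carbamate 6 (via 7) to the carbamate 2 of the commercial phenol 1. The carbamate directs metalation (3, 4, 5) to the carbon between itself and a methoxy group and can afterwards be exchanged for triflate. Ether 10 is the O‑methyl derivative of the commercial alcohol 9.

## Alternatives that were turned down

Alternative 1: Ring C is cut at C2–C3. In ester A2 the aroyl group sits on O1. Base forms the enolate of the α‑(methoxymethoxy)acetyl group, its carbon (C3) takes the aroyl carbon (C2) from O1 in a Baker–Venkataraman shift, and the diketone phenoxide closes with loss of water to A1.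
- For: the C3 oxygen is in place before ring closure, so there is no oxidative cyclisation and no five‑membered (aurone) branch. On this point it is stronger than the chosen route. The acetal groups also leave in dilute acid at modest temperature, which is gentler in temperature than the hot thiolate of step 10.
- Against: it is a plan for ring C only. A2 already contains the quaternary carbon on C8 and three differently protected ring A oxygens, all of which must come from a separate reverse prenylation and selective protection. The ester must be made on the hydroxyl wedged between the acyl group and the tertiary alkyl group. Both the cyclodehydration and the final acetal removal use acid next to the tertiary allyl group, the last with the C7 hydroxyl free.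
- Comparison: four acetal installations, an α‑oxygenated ketone and an extra acylation make it longer. The chosen route accepts a weaker ring C closure and in return makes C8–C1'' and C7–O in one step from 1.

Alternative 2: Ring A is built from two acyclic or small‑ring partners. Heating A4 opens it to a vinylketene, which adds to the siloxyalkyne A5; ring opening, 6π closure and tautomerisation (Danheiser benzannulation) give A3 with C8–C8a, C6–C7 and C4a–C8a formed.
- For: the three ring A oxygens emerge as free hydroxyl (future O1), silyl ether (O7) and ethyl ether (O5). The question that step 7 of the chosen route must answer by a selective demethylation is answered here by construction, and O7 is unveiled by fluoride. The quaternary carbon comes in on the alkyne, so no bond is made to a crowded aromatic carbon. On both points it is stronger.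
- Against: A5 is an ynol silyl ether with a quaternary propargylic carbon and needs several steps of sensitive chemistry, and A4 must also be prepared. In the ketene–alkyne union the alkyne carbon carrying the tertiary group must bond to the ketene carbonyl carbon, the most hindered combination. The C5 ethyl ether is no easier to cleave than a methyl ether, and the acyl group on C4a still has to be introduced.
- Comparison: it is clearly longer. The chosen route offers a two‑bond step on a cheap aromatic and a symmetric intermediate 13, at the price of telling two methoxy groups apart later.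

Alternative 3: Ring A is folded from the symmetric tetracarbonyl chain A7. A magnesium alkoxide templates attack of the methylene carbon between ester and ketone (future C4a) on the far ester carbonyl (future C5), and enolisation gives the aromatic triol ester A6.
- For: the symmetry of A7 allows only one folding, and C4a carries its carbonyl carbon (C4) from the start. The aryl–acyl bond that the chosen route makes in step 6 is therefore not needed, which is a real advantage.
- Against: A7 has a tertiary allyl group on the central carbon of a 1,3‑diketone flanked by two β‑keto ester arms. It cannot be reached by alkylation, because tertiary allyl electrophiles couple at their primary end and the outer methylenes compete, and such chains also close through oxygen to pyranones. A6 emerges as an unprotected triol with a free hydroxyl beside the tertiary allyl group. Its oxygens must then be told apart and its ester turned into the enone, all on an acid‑sensitive, unprotected ring.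
- Comparison: longer and less controlled. The chosen route keeps every oxygen protected from the start.

Key step: step 5

Remark on the chemistry: the reagents that appear only on the reagent lines (isopropyl isocyanate, TMSCl, PhNTf2, MeI, N‑methoxy‑N‑methylacetamide, H2O2) are taken as purchased. Intermediates 20 and 22 are racemic and their stereocentres disappear before the target.

## Route

Step 1
Reactants: 1 3,5-dimethoxyphenol
Product: 2 3,5-dimethoxyphenyl N-(propan-2-yl)carbamate
Conditions: iPrNCO, Et3N (cat.), CH2Cl2, rt
Reagents that add atoms: isopropyl isocyanate, CC(C)N=C=O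
Why: Base‑catalysed addition of the phenol to the isocyanate (carbamoylation) gives an N‑monosubstituted aryl carbamate, a strong ortho‑directing group that can later be removed by elimination.

Step 2
Reactants: 2 3,5-dimethoxyphenyl N-(propan-2-yl)carbamate
Product: 6 3,5-dimethoxy-2-(trimethylsilyl)phenyl N-(propan-2-yl)carbamate, via N-silyl carbamate 3 (not isolated), via ortho-lithiated N-silyl carbamate 4 (not isolated), via C,N-bis(trimethylsilyl) carbamate 5 (not isolated)
Conditions: TMSOTf, TMEDA, Et2O, 0 °C → rt; n-BuLi, TMEDA, −78 °C; TMSCl, −78 °C → rt; H2O
Reagents that add atoms: chlorotrimethylsilane, C[Si](C)(C)Cl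
Why: In situ N‑silylation masks the N–H, after which directed ortho‑metalation should occur between the carbamate and a methoxy group; both such sites are equivalent, and the carbamate outranks methoxy as a director, so the site between the two methoxy groups should not compete. The aryllithium is silylated on carbon, and the labile N–Si bond is lost on neutral aqueous work‑up, which avoids protodesilylation of the electron‑rich arylsilane.

Step 3
Reactants: 6 3,5-dimethoxy-2-(trimethylsilyl)phenyl N-(propan-2-yl)carbamate
Product: 8 3,5-dimethoxy-2-(trimethylsilyl)phenyl trifluoromethanesulfonate, via silylphenol 7 (not isolated)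
Conditions: Et2NH, DBU, MeCN, 40 °C; then PhNTf2, rt
Reagents that add atoms: N-phenylbis(trifluoromethanesulfonimide), O=S(=O)(N(c1ccccc1)S(=O)(=O)C(F)(F)F)C(F)(F)F
Why: DBU removes the carbamate N–H and the aryloxide is expelled (E1cB) with isopropyl isocyanate, which Et2NH traps as a urea. The phenoxide is then O‑sulfonylated by PhNTf2 in the same flask (one‑pot carbamate cleavage and triflation) under conditions too mild to cleave the C–Si bond.

Step 4
Reactants: 9 3-methylbut-2-en-1-ol
Product: 10 1-methoxy-3-methylbut-2-ene
Conditions: NaH, MeI, diglyme, 0 °C → rt; distillation from the mixture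
Reagents that add atoms: iodomethane, CI
Why: Williamson ether synthesis; the primary allylic alkoxide displaces iodide from iodomethane (SN2) without touching the alkene, and the volatile ether is separated from the high‑boiling solvent by distillation.

Step 5
Reactants: 8 3,5-dimethoxy-2-(trimethylsilyl)phenyl trifluoromethanesulfonate; 10 1-methoxy-3-methylbut-2-ene
Product: 13 1,3,5-trimethoxy-2-(2-methylbut-3-en-2-yl)benzene, via 3,5-dimethoxybenzyne 11 (not isolated), via aryl anion–oxonium zwitterion 12 (not isolated)
Conditions: CsF, 18-crown-6 (cat.), 10 as solvent (large excess), PhMe co-solvent, 4 Å MS, 60 °C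
Reagents that add atoms: none
Why: Proposed new method: fluoride attacks silicon in 8 and triflate leaves, giving aryne 11; the ether oxygen of 10 then adds to the aryne carbon remote from the flanking methoxy group (future C7), because that methoxy group is inductively withdrawing and distorts the triple bond so that negative charge builds up on the carbon next to it (future C8), which gives zwitterion 12. In 12 the in‑plane aryl anion, C7, the oxonium oxygen, the CH2, the CH and the CMe2 terminus form a six‑atom array, and a charge‑accelerated [3,3] shift makes C8–C1'' while the O–CH2 bond breaks, so that a neutral aryl methyl ether results and the allyl unit arrives inverted, with the quaternary carbon on the ring. The closest known reaction type is the aryne aza‑Claisen rearrangement of tertiary allylamines, in which an aryl anion/allylammonium zwitterion undergoes the same shift, together with the known capture of arynes by ether oxygen to give aryloxonium zwitterions; the combination on an allyl alkyl ether is what is new. No ring is closed and no stereocentre is formed. The step needs regioselective O‑addition, secured by the methoxy group next to the triple bond (the opposite sense would give an unsymmetrical 1,2,4‑trioxygenated arene, whereas 13 has a mirror plane), and it needs the shift to outrun proton transfer to the aryl anion, dealkylation of the oxonium ion by fluoride and ene reaction of 11 at the trisubstituted alkene of 10. A medium without acidic C–H bonds or other nucleophilic solvents, the use of 10 as solvent, slow heterogeneous release of 11, and a shift that is intramolecular, six‑membered and expels a neutral leaving group should favour the wanted path; attack at the CH2 end would need a four‑membered array, so the linear prenyl isomer is not expected.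

Step 6
Reactants: 13 1,3,5-trimethoxy-2-(2-methylbut-3-en-2-yl)benzene
Product: 16 1-[2,4,6-trimethoxy-3-(2-methylbut-3-en-2-yl)phenyl]ethan-1-one, via aryllithium 14 (not isolated), via tetrahedral lithium adduct 15 (not isolated)
Conditions: n-BuLi, TMEDA, THF, 0 °C; MeC(O)N(OMe)Me, −78 °C → rt; H2O
Reagents that add atoms: N-methoxy-N-methylacetamide, CC(=O)N(C)OC
Why: Directed ortho‑metalation at one of the two equivalent ring C–H bonds, each flanked by two methoxy groups, followed by Weinreb ketone synthesis; the chelated tetrahedral adduct 15 releases the ketone only on work‑up, so no tertiary alcohol forms. This base‑mediated acylation is preferred to a Friedel–Crafts reaction because acid could ionise or shift the tertiary allyl group on this very electron‑rich ring.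

Step 7
Reactants: 16 1-[2,4,6-trimethoxy-3-(2-methylbut-3-en-2-yl)phenyl]ethan-1-one
Product: 18 1-[2-hydroxy-4,6-dimethoxy-3-(2-methylbut-3-en-2-yl)phenyl]ethan-1-one, via dichloroboron chelate 17 (not isolated)
Conditions: BCl3 (1.2 equiv), CH2Cl2, −78 → 0 °C; cold aq. NaHCO3
Reagents that add atoms: none
Why: Chelation‑controlled ether cleavage: BCl3 binds the carbonyl oxygen and an ortho methoxy oxygen in a six‑membered chelate and chloride removes the methyl group by SN2. The methoxy group wedged between the acetyl and the tertiary alkyl group is twisted out of the ring plane, which makes its oxygen the better donor and its cleavage strain‑releasing, and the carbonyl oxygen, the small end of the acetyl group, should turn toward this crowded side. The para methoxy group has no chelating partner and should survive at low temperature, and the cold basic quench protects the vinyl group from HCl.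

Step 8
Reactants: 18 1-[2-hydroxy-4,6-dimethoxy-3-(2-methylbut-3-en-2-yl)phenyl]ethan-1-one; 19 4-methoxybenzaldehyde
Product: 21 (E)-1-[2-hydroxy-4,6-dimethoxy-3-(2-methylbut-3-en-2-yl)phenyl]-3-(4-methoxyphenyl)prop-2-en-1-one, via aldol adduct 20 (not isolated)
Conditions: KOH, EtOH/H2O, rt; aq. NH4Cl
Reagents that add atoms: none
Why: Claisen–Schmidt condensation: the methyl ketone enolate adds to the non‑enolisable aldehyde and aldol 20 loses water (E1cB) to the conjugated enone, the E geometry being the thermodynamically favoured one.

Step 9
Reactants: 21 (E)-1-[2-hydroxy-4,6-dimethoxy-3-(2-methylbut-3-en-2-yl)phenyl]-3-(4-methoxyphenyl)prop-2-en-1-one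
Product: 23 3-hydroxy-5,7-dimethoxy-2-(4-methoxyphenyl)-8-(2-methylbut-3-en-2-yl)chromen-4-one, via trans-dihydroflavonol 22 (not isolated)
Conditions: 30% H2O2, aq. NaOH, MeOH/THF, 0 °C → rt; aq. NH4Cl
Reagents that add atoms: hydrogen peroxide, OO
Why: Algar–Flynn–Oyamada reaction: the phenoxide adds to the enone β‑carbon (6‑endo oxa‑Michael closure of ring C), the enolate is hydroxylated by H2O2 to the trans‑dihydroflavonol 22, and 22 is dehydrogenated in the alkaline peroxide medium to the flavonol. Nucleophilic peroxide does not attack the isolated vinyl group, and the medium is free of acid.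

Step 10
Reactants: 23 3-hydroxy-5,7-dimethoxy-2-(4-methoxyphenyl)-8-(2-methylbut-3-en-2-yl)chromen-4-one
Product: 24 3,5,7-trihydroxy-2-(4-hydroxyphenyl)-8-(2-methylbut-3-en-2-yl)chromen-4-one
Conditions: NaSEt (excess), DMF, 140 °C, Ar, degassed; cold dilute HCl to pH 5
Reagents that add atoms: none
Why: SN2 demethylation of aryl methyl ethers by a soft thiolate in a dipolar aprotic solvent; the O7 and O4' ethers are vinylogous esters of the C4 carbonyl and leave as stabilised phenoxides, and the O5 ether leaves as an ortho‑acyl phenoxide held by the sodium ion. The medium is basic throughout, so the tertiary allyl group beside the C7 oxygen is neither cyclised nor ionised.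

## Compound list

1 | 3,5-dimethoxyphenol | COc1cc(O)cc(OC)c1 | starting material
2 | 3,5-dimethoxyphenyl N-(propan-2-yl)carbamate | COc1cc(OC)cc(OC(=O)NC(C)C)c1 | intermediate
3 | 3,5-dimethoxyphenyl N-(propan-2-yl)-N-(trimethylsilyl)carbamate | COc1cc(OC)cc(OC(=O)N(C(C)C)[Si](C)(C)C)c1 | intermediate (not isolated)
4 | 2-lithio-3,5-dimethoxyphenyl N-(propan-2-yl)-N-(trimethylsilyl)carbamate | [Li]c1c(OC)cc(OC)cc1OC(=O)N(C(C)C)[Si](C)(C)C | intermediate (not isolated)
5 | 3,5-dimethoxy-2-(trimethylsilyl)phenyl N-(propan-2-yl)-N-(trimethylsilyl)carbamate | COc1cc(OC)c([Si](C)(C)C)c(OC(=O)N(C(C)C)[Si](C)(C)C)c1 | intermediate (not isolated)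
6 | 3,5-dimethoxy-2-(trimethylsilyl)phenyl N-(propan-2-yl)carbamate | COc1cc(OC)c([Si](C)(C)C)c(OC(=O)NC(C)C)c1 | intermediate
7 | 3,5-dimethoxy-2-(trimethylsilyl)phenol (present as its DBU salt) | COc1cc(O)c([Si](C)(C)C)c(OC)c1 | intermediate (not isolated)
8 | 3,5-dimethoxy-2-(trimethylsilyl)phenyl trifluoromethanesulfonate | COc1cc(OC)c([Si](C)(C)C)c(OS(=O)(=O)C(F)(F)F)c1 | intermediate
9 | 3-methylbut-2-en-1-ol | CC(C)=CCO | starting material
10 | 1-methoxy-3-methylbut-2-ene | COCC=C(C)C | intermediate
11 | 3,5-dimethoxybenzyne (1,2-didehydro-3,5-dimethoxybenzene) | COC1=CC(OC)=CC#C1 | intermediate (not isolated)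
12 | 4,6-dimethoxy-2-[methyl(3-methylbut-2-en-1-yl)oxonio]benzen-1-ide | COc1cc(OC)[c-]c([O+](C)CC=C(C)C)c1 | intermediate (not isolated)
13 | 1,3,5-trimethoxy-2-(2-methylbut-3-en-2-yl)benzene | C=CC(C)(C)c1c(OC)cc(OC)cc1OC | intermediate
14 | [2,4,6-trimethoxy-3-(2-methylbut-3-en-2-yl)phenyl]lithium | [Li]c1c(OC)cc(OC)c(C(C)(C)C=C)c1OC | intermediate (not isolated)
15 | lithium 1-[methoxy(methyl)amino]-1-[2,4,6-trimethoxy-3-(2-methylbut-3-en-2-yl)phenyl]ethan-1-olate | C=CC(C)(C)c1c(OC)cc(OC)c(C(C)(O[Li])N(C)OC)c1OC | intermediate (not isolated)
16 | 1-[2,4,6-trimethoxy-3-(2-methylbut-3-en-2-yl)phenyl]ethan-1-one | C=CC(C)(C)c1c(OC)cc(OC)c(C(C)=O)c1OC | intermediate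
17 | [2-acetyl-3,5-dimethoxy-6-(2-methylbut-3-en-2-yl)phenoxy]dichloroborane | C=CC(C)(C)c1c(OC)cc(OC)c(C(C)=O)c1OB(Cl)Cl | intermediate (not isolated)
18 | 1-[2-hydroxy-4,6-dimethoxy-3-(2-methylbut-3-en-2-yl)phenyl]ethan-1-one | C=CC(C)(C)c1c(OC)cc(OC)c(C(C)=O)c1O | intermediate
19 | 4-methoxybenzaldehyde | COc1ccc(C=O)cc1 | starting material
20 | 3-hydroxy-1-[2-hydroxy-4,6-dimethoxy-3-(2-methylbut-3-en-2-yl)phenyl]-3-(4-methoxyphenyl)propan-1-one (racemic) | C=CC(C)(C)c1c(OC)cc(OC)c(C(=O)CC(O)c2ccc(OC)cc2)c1O | intermediate (not isolated)
21 | (E)-1-[2-hydroxy-4,6-dimethoxy-3-(2-methylbut-3-en-2-yl)phenyl]-3-(4-methoxyphenyl)prop-2-en-1-one | C=CC(C)(C)c1c(OC)cc(OC)c(C(=O)/C=C/c2ccc(OC)cc2)c1O | intermediate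
22 | rac-(2R,3R)-3-hydroxy-5,7-dimethoxy-2-(4-methoxyphenyl)-8-(2-methylbut-3-en-2-yl)-2,3-dihydrochromen-4-one (trans; one enantiomer drawn) | O=C1[C@H](O)[C@@H](c2ccc(OC)cc2)Oc2c1c(OC)cc(OC)c2C(C)(C)C=C | intermediate (not isolated)
23 | 3-hydroxy-5,7-dimethoxy-2-(4-methoxyphenyl)-8-(2-methylbut-3-en-2-yl)chromen-4-one | C=CC(C)(C)c1c(OC)cc(OC)c2c(=O)c(O)c(-c3ccc(OC)cc3)oc12 | intermediate
24 | 3,5,7-trihydroxy-2-(4-hydroxyphenyl)-8-(2-methylbut-3-en-2-yl)chromen-4-one | C=CC(C)(C)c1c(O)cc(O)c2c(=O)c(O)c(-c3ccc(O)cc3)oc12 | target

## Step count and least certain steps

Total: 10 steps. Longest linear sequence: 9 steps (1, 2, 3, 5, 6, 7, 8, 9, 10 from compound 1); step 4 is a one‑step side branch.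

Step 5 (key step, the one proposed as a new method). The most likely failure is that capture of the aryne by the weakly nucleophilic ether oxygen loses to other ways of consuming the aryne: ene reaction or cycloaddition at the trisubstituted alkene of 10, addition of fluoride, or self‑condensation. The zwitterion may also collapse by proton transfer or by dealkylation of the oxonium ion before the shift, which is slowed by the crowding around a carbanion flanked by two oxygen substituents that must attack a fully substituted carbon. Fallback by known chemistry, setting out from 1 and returning at 13: O‑alkylation of 1 with 1‑bromo‑3‑methylbut‑2‑ene (K2CO3, acetone) should give 1,3-dimethoxy-5-[(3-methylbut-2-en-1-yl)oxy]benzene F1. Heating in N,N‑diethylaniline at about 190 °C should bring about the aromatic Claisen rearrangement to either of the two equivalent ortho positions, with allyl inversion, giving 3,5-dimethoxy-2-(2-methylbut-3-en-2-yl)phenol F2. O‑Methylation (MeI, K2CO3, acetone) then gives 13.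

Step 7. The cleavage may take the wrong ortho methoxy group, the one with only a hydrogen neighbour, or both. The two ethers differ only in their steric surroundings, and the wrong choice would place the allyl group on C6 after ring closure. Fallback from 16, returning at 18: both ortho ethers are cleaved with BBr3 (2.2 equiv, CH2Cl2, −78 → 0 °C, NaHCO3 quench) to 1-[2,6-dihydroxy-4-methoxy-3-(2-methylbut-3-en-2-yl)phenyl]ethan-1-one F3. The unshielded hydroxyl is then methylated with one equivalent of MeI and K2CO3 in acetone; the hydroxyl next to the tertiary alkyl group is shielded and stays in the hydrogen bond to the carbonyl. The selectivity is thus moved from a deprotection to a sterically controlled reprotection, and the product is 18.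

Step 9. The oxidative cyclisation may be diverted to the five‑membered closure (attack at the α‑carbon, the aurone mode). A substituent at C6' of the chalcone, here the methoxy group, twists the enone and is known to favour this mode. Fallback from 21, returning at 23: isomerisation with NaOAc in refluxing EtOH should give racemic 5,7-dimethoxy-2-(4-methoxyphenyl)-8-(2-methylbut-3-en-2-yl)-2,3-dihydrochromen-4-one F4. Dehydrogenation with DDQ in refluxing dioxane gives 5,7-dimethoxy-2-(4-methoxyphenyl)-8-(2-methylbut-3-en-2-yl)chromen-4-one F5. Deprotonation at C3 with LiN(iPr)2 in THF at −78 °C gives [5,7-dimethoxy-2-(4-methoxyphenyl)-8-(2-methylbut-3-en-2-yl)-4-oxochromen-3-yl]lithium F6, which is trapped with B(OMe)3 as dimethyl [5,7-dimethoxy-2-(4-methoxyphenyl)-8-(2-methylbut-3-en-2-yl)-4-oxochromen-3-yl]boronate F7 and oxidised with H2O2 to 23. The ring size is fixed here before the C3 oxygen is introduced.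

Step 10. The third ether, on O5, may not be cleaved once two or three phenoxide charges sit on the molecule. Prolonged heating risks radical addition of liberated thiol to the vinyl group and oxidative degradation of the polyanion. Fallback from 23, returning at 24: BCl3 (CH2Cl2, −78 → 0 °C, NaHCO3 quench) removes the O5 methyl group through the chelate with the C4 carbonyl, at a stage where O7 is still methylated and cannot add to the vinyl group. This gives 3,5-dihydroxy-7-methoxy-2-(4-methoxyphenyl)-8-(2-methylbut-3-en-2-yl)chromen-4-one F8. The two remaining para‑type ethers are then cleaved with NaSEt in DMF at a lower temperature to give 24.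

Step 6. The hindered aryllithium 14 may take a proton from the acetyl group of the amide (enolisation) and so return 13 in place of acyl transfer. Fallback from 13, going directly to 16: Friedel–Crafts acetylation with acetyl chloride and SnCl4 in CH2Cl2 at −78 °C in the presence of 2,6‑di‑tert‑butylpyridine as proton scavenger. The very high nucleophilicity of the ring allows the low temperature that keeps the tertiary allyl group in place. No new compound is made on this way (F0).

## Further compounds

F1 | step 5 | 1,3-dimethoxy-5-[(3-methylbut-2-en-1-yl)oxy]benzene | COc1cc(OC)cc(OCC=C(C)C)c1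
F2 | step 5 | 3,5-dimethoxy-2-(2-methylbut-3-en-2-yl)phenol | C=CC(C)(C)c1c(O)cc(OC)cc1OC
F3 | step 7 | 1-[2,6-dihydroxy-4-methoxy-3-(2-methylbut-3-en-2-yl)phenyl]ethan-1-one | C=CC(C)(C)c1c(OC)cc(O)c(C(C)=O)c1O
F4 | step 9 | 5,7-dimethoxy-2-(4-methoxyphenyl)-8-(2-methylbut-3-en-2-yl)-2,3-dihydrochromen-4-one (racemic) | C=CC(C)(C)c1c(OC)cc(OC)c2c1OC(c1ccc(OC)cc1)CC2=O
F5 | step 9 | 5,7-dimethoxy-2-(4-methoxyphenyl)-8-(2-methylbut-3-en-2-yl)chromen-4-one | C=CC(C)(C)c1c(OC)cc(OC)c2c(=O)cc(-c3ccc(OC)cc3)oc12
F6 | step 9 | [5,7-dimethoxy-2-(4-methoxyphenyl)-8-(2-methylbut-3-en-2-yl)-4-oxochromen-3-yl]lithium | C=CC(C)(C)c1c(OC)cc(OC)c2c(=O)c([Li])c(-c3ccc(OC)cc3)oc12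
F7 | step 9 | dimethyl [5,7-dimethoxy-2-(4-methoxyphenyl)-8-(2-methylbut-3-en-2-yl)-4-oxochromen-3-yl]boronate | C=CC(C)(C)c1c(OC)cc(OC)c2c(=O)c(B(OC)OC)c(-c3ccc(OC)cc3)oc12
F8 | step 10 | 3,5-dihydroxy-7-methoxy-2-(4-methoxyphenyl)-8-(2-methylbut-3-en-2-yl)chromen-4-one | C=CC(C)(C)c1c(OC)cc(O)c2c(=O)c(O)c(-c3ccc(OC)cc3)oc12
F0 | step 6 | none | none
A1 | alternative 1 | 3,5,7-tris(methoxymethoxy)-2-[4-(methoxymethoxy)phenyl]-8-(2-methylbut-3-en-2-yl)chromen-4-one | C=CC(C)(C)c1c(OCOC)cc(OCOC)c2c(=O)c(OCOC)c(-c3ccc(OCOC)cc3)oc12
A2 | alternative 1 | 2-[2-(methoxymethoxy)acetyl]-3,5-bis(methoxymethoxy)-6-(2-methylbut-3-en-2-yl)phenyl 4-(methoxymethoxy)benzoate | C=CC(C)(C)c1c(OCOC)cc(OCOC)c(C(=O)COCOC)c1OC(=O)c1ccc(OCOC)cc1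
A3 | alternative 2 | 5-ethoxy-2-(2-methylbut-3-en-2-yl)-3-(triisopropylsilyloxy)phenol | C=CC(C)(C)c1c(O)cc(OCC)cc1O[Si](C(C)C)(C(C)C)C(C)C
A4 | alternative 2 | 3-ethoxycyclobut-2-en-1-one | CCOC1=CC(=O)C1
A5 | alternative 2 | [(3,3-dimethylpent-4-en-1-yn-1-yl)oxy]tri(propan-2-yl)silane | C=CC(C)(C)C#CO[Si](C(C)C)(C(C)C)C(C)C
A6 | alternative 3 | methyl 2,4,6-trihydroxy-3-(2-methylbut-3-en-2-yl)benzoate | COC(=O)c1c(O)cc(O)c(C(C)(C)C=C)c1O
A7 | alternative 3 | dimethyl 4-(2-methylbut-3-en-2-yl)-3,5-dioxoheptanedioate | COC(=O)CC(=O)C(C(C)(C)C=C)C(=O)CC(=O)OC
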